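**Retrosynthetic overview**

1. Target 21 ⇐ esterifications (angelate on O4 after unmasking a C–B bond, benzoate on O8) ⇐ 16, whose 1α-OAc/8β-OH pair comes from an Evans–Tishchenko reduction of β-hydroxy enone 15, itself from dione 14 by anti-directed reduction.
2. 14 ⇐ intramolecular aldol closing the cyclopentane (C2–C3 bond) ⇐ β-boryl triketone 13 ⇐ conjugate borylation of dienone 12 ⇐ Nozaki–Hiyama–Kishi coupling and oxidation of alkenyl iodide 9.
3. 9 ⇐ enone formation and β-methylation of 6 ⇐ key step: enantioselective one-carbon ring expansion of 2-iodocyclohex-2-enone 2 with 3-diazobutan-2-one 5 (1,2-alkenyl shift), which sets the quaternary centre.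
4. Ring order: six-membered enone → seven-membered ring (step 3) → five-membered ring (step 9).

Assumption: bicyclic compounds carry azulene locants (C1–C3 five-membered ring, C3a, C4–C8 seven-membered ring, C8a); β is the face of the 8a-methyl group, α the opposite face; the SMILES strings fix the configurations.
Assumption: in ligand-controlled step 3 the ligand antipode named is the one that gives the configuration drawn; if the sense of induction proves opposite, its mirror image is used. Step 8, also ligand-controlled, is written for the ligand antipode that gives 13.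

**Route**

Step 1
Reactants: 1 cyclohex-2-en-1-one
Product: 2 2-iodocyclohex-2-en-1-one
Conditions: I2, pyridine, CH2Cl2, 0 °C → rt
Reagents that add atoms: iodine, II
Why: Johnson α-iodination: conjugate addition of pyridine, iodination of the enolate and E1cB loss of pyridine give the α-iodoenone; no stereocentre is formed.

Step 2
Reactants: 3 butane-2,3-dione
Product: 5 3-diazobutan-2-one, via monotosylhydrazone 4 (not isolated)
Conditions: TsNHNH2, MeOH, 0 °C; then aq. NaOH, CH2Cl2, 0 °C
Reagents that add atoms: 4-methylbenzenesulfonohydrazide, Cc1ccc(cc1)S(=O)(=O)NN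
Why: Mono-condensation of the 1,2-diketone with tosylhydrazide and base-induced loss of sulfinate (Bamford–Stevens-type diazo formation) give the acceptor-stabilised diazo ketone; no stereocentre.

Step 3
Reactants: 2 2-iodocyclohex-2-en-1-one; 5 3-diazobutan-2-one
Product: 6 (2R)-2-acetyl-3-iodo-2-methylcyclohept-3-en-1-one
Conditions: 5 (1.3 equiv, slow addition), Sc(OTf)3 (10 mol %), chiral N,N′-dioxide ligand (L-pipecolic-acid-derived, 2,6-diisopropylanilide arms, 11 mol %), 4 Å MS, CH2Cl2, −30 °C
Reagents that add atoms: none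
Why: Proposed new method: the Sc(III)-bound enone carbonyl is attacked 1,2 by the tertiary diazo carbon on the ligand-exposed face, and the β-oxido diazonium collapses by anti-periplanar 1,2-shift of the sp2 (iodoalkenyl) carbon, favoured over CH2 by π-participation, with loss of N2, which expands the ring and fixes the non-epimerisable (R)-quaternary centre; the closest known reaction type is the chiral-Lewis-acid-catalysed Tiffeneau–Demjanov-type ring expansion of cyclohexanones with α-alkyl-α-diazo esters (alkyl migration), not yet shown for enones, alkenyl migration or α-diazo ketones.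

Step 4
Reactants: 6 (2R)-2-acetyl-3-iodo-2-methylcyclohept-3-en-1-one
Product: 7 (2R)-2-acetyl-3-iodo-2-methylcyclohepta-3,6-dien-1-one
Conditions: IBX (2.5 equiv), DMSO–fluorobenzene, 70 °C
Reagents that add atoms: none
Why: IBX dehydrogenation through the only enolisable ring position (C7; C2 is quaternary and the acetyl group has no β-hydrogen) gives the C6=C7 enone, and it avoids a Pd(0)-generating Saegusa oxidation in the presence of the alkenyl iodide.

Step 5
Reactants: 7 (2R)-2-acetyl-3-iodo-2-methylcyclohepta-3,6-dien-1-one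
Product: 9 (2R)-2-acetyl-3-iodo-2,6-dimethylcyclohepta-3,6-dien-1-one, via silyl enol ether 8 (not isolated)
Conditions: MeMgBr (1.2 equiv), CuBr·SMe2 (10 mol %), TMSCl (2 equiv), THF, −78 °C; then IBX·4-methoxypyridine N-oxide, DMSO, rt
Reagents that add atoms: methylmagnesium bromide, C[Mg]Br
Why: TMSCl-accelerated copper-catalysed 1,4-addition of the methyl Grignard reagent to the β-unsubstituted ring enone (the alkenyl iodide and the hindered ketones are inert at −78 °C) gives the silyl enol ether regiospecifically, and IBX·MPO dehydrogenation of that enol ether returns the enone now carrying the C6 methyl, erasing the transient C6 stereocentre.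

Step 6
Reactants: 9 (2R)-2-acetyl-3-iodo-2,6-dimethylcyclohepta-3,6-dien-1-one; 10 2-methylpropanal
Product: 11 (2R)-2-acetyl-3-(1-hydroxy-2-methylpropyl)-2,6-dimethylcyclohepta-3,6-dien-1-one (carbinol epimers)
Conditions: CrCl2 (4 equiv), NiCl2 (2 mol %), DMF, rt
Reagents that add atoms: none
Why: Nozaki–Hiyama–Kishi coupling: Ni-catalysed insertion into the alkenyl iodide and transmetalation to Cr(III) give an alkenylchromium species that adds only to the aldehyde and leaves the ketones and the enone untouched; the new carbinol centre forms unselectively and is erased in step 7.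

Step 7
Reactants: 11 (2R)-2-acetyl-3-(1-hydroxy-2-methylpropyl)-2,6-dimethylcyclohepta-3,6-dien-1-one
Product: 12 (2R)-2-acetyl-2,6-dimethyl-3-(2-methylpropanoyl)cyclohepta-3,6-dien-1-one
Conditions: Dess–Martin periodinane, NaHCO3, CH2Cl2, 0 °C → rt
Reagents that add atoms: none
Why: Dess–Martin oxidation of the allylic alcohol to the enone under buffered, non-nucleophilic conditions that spare the non-enolisable 1,3-diketone; no stereocentre.

Step 8
Reactants: 12 (2R)-2-acetyl-2,6-dimethyl-3-(2-methylpropanoyl)cyclohepta-3,6-dien-1-one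
Product: 13 (2R,3R,4S)-2-acetyl-2,6-dimethyl-3-(2-methylpropanoyl)-4-(4,4,5,5-tetramethyl-1,3,2-dioxaborolan-2-yl)cyclohept-6-en-1-one
Conditions: B2pin2 (1.1 equiv), CuCl (5 mol %), Josiphos (6 mol %, the enantiomer that gives the (4S) product), NaOt-Bu (5 mol %), MeOH (2 equiv), THF, 0 °C
Reagents that add atoms: bis(pinacolato)diboron, CC1(C)OB(OC1(C)C)B1OC(C)(C)C(C)(C)O1
Why: Copper-catalysed conjugate borylation: the Josiphos–Cu–Bpin complex adds to the β-monosubstituted isobutyryl enone (the β,β-disubstituted ring enone reacts far more slowly) and places boron on C4 on the face anti to the C2 methyl under catalyst control, while C3, still epimerisable next to the ketone, is protonated to leave the isobutyryl trans to the boryl group; the C–B bond then serves as a masked hydroxyl.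

Step 9
Reactants: 13 (2R,3R,4S)-2-acetyl-2,6-dimethyl-3-(2-methylpropanoyl)-4-(pinacolboryl)cyclohept-6-en-1-one
Product: 14 3β-hydroxy-6,8aβ-dimethyl-3α-(propan-2-yl)-4α-(pinacolboryl)-3aα-H-2,3,3a,4,5,8a-hexahydroazulene-1,8-dione
Conditions: LiHMDS (1.05 equiv), THF, −78 °C; AcOH quench at −78 °C
Reagents that add atoms: none
Why: Intramolecular aldol addition: kinetic deprotonation of the least hindered methyl ketone and 5-exo attack of its lithium enolate on the isopropyl ketone close the cyclopentane, the isopropyl group taking the face away from the boryl-bearing C4 so that the tertiary hydroxyl forms cis to C4 (3β), and the trans ring fusion follows from the configurations set in steps 3 and 8.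

Step 10
Reactants: 14 3β-hydroxy-6,8aβ-dimethyl-3α-(propan-2-yl)-4α-(pinacolboryl)-2,3,3a,4,5,8a-hexahydroazulene-1,8-dione
Product: 15 1α,3β-dihydroxy-6,8aβ-dimethyl-3α-(propan-2-yl)-4α-(pinacolboryl)-3aα-H-1,2,3,3a,4,5-hexahydroazulen-8(8aH)-one
Conditions: Me4NBH(OAc)3 (2 equiv), MeCN–AcOH, −40 °C
Reagents that add atoms: none
Why: Evans–Saksena reduction: the acetoxyborohydride bound to the 3β-hydroxyl delivers hydride intramolecularly to the β face of the saturated C1 ketone, giving the 1α-alcohol (1,3-anti diol), while the conjugated, less electrophilic C8 enone is left alone at this temperature and stoichiometry.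

Step 11
Reactants: 15 1α,3β-dihydroxy-6,8aβ-dimethyl-3α-(propan-2-yl)-4α-(pinacolboryl)-1,2,3,3a,4,5-hexahydroazulen-8(8aH)-one
Product: 16 1α-acetoxy-6,8aβ-dimethyl-3α-(propan-2-yl)-4α-(pinacolboryl)-3aα-H-1,2,3,3a,4,5,8,8a-octahydroazulene-3β,8β-diol
Conditions: MeCHO (8 equiv), SmI2 (30 mol %), THF, −10 °C
Reagents that add atoms: acetaldehyde, CC=O
Why: Evans–Tishchenko reduction: the Sm(III)-bound hemiacetal formed from acetaldehyde and the 1α-hydroxyl transfers hydride intramolecularly to the enone carbonyl (1,2) through a chair transition state, giving the 1,3-anti 8β-alcohol and leaving the acetate on O1, so the two secondary oxygens are differentiated in the same step.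

Step 12
Reactants: 16 1α-acetoxy-6,8aβ-dimethyl-3α-(propan-2-yl)-4α-(pinacolboryl)-1,2,3,3a,4,5,8,8a-octahydroazulene-3β,8β-diol
Product: 17 1α-acetoxy-8β-benzoyloxy-6,8aβ-dimethyl-3α-(propan-2-yl)-4α-(pinacolboryl)-3aα-H-1,2,3,3a,4,5,8,8a-octahydroazulen-3β-ol
Conditions: BzCl, DMAP, pyridine, CH2Cl2, rt
Reagents that add atoms: benzoyl chloride, O=C(Cl)c1ccccc1
Why: DMAP-catalysed acylation of the only secondary hydroxyl; the tertiary 3β-OH does not react under these conditions.

Step 13
Reactants: 17 1α-acetoxy-8β-benzoyloxy-6,8aβ-dimethyl-3α-(propan-2-yl)-4α-(pinacolboryl)-1,2,3,3a,4,5,8,8a-octahydroazulen-3β-ol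
Product: 18 1α-acetoxy-8β-benzoyloxy-6,8aβ-dimethyl-3α-(propan-2-yl)-3aα-H-1,2,3,3a,4,5,8,8a-octahydroazulene-3β,4α-diol
Conditions: NaBO3·4H2O, THF–H2O, rt
Reagents that add atoms: sodium perborate, [Na+].[O-]OB=O
Why: Perborate oxidation of the secondary alkylboronate proceeds by 1,2-migration of carbon from boron to oxygen with retention, unveiling the 4α-hydroxyl without touching the two esters.

Step 14
Reactants: 18 1α-acetoxy-8β-benzoyloxy-6,8aβ-dimethyl-3α-(propan-2-yl)-1,2,3,3a,4,5,8,8a-octahydroazulene-3β,4α-diol; 19 (2Z)-2-methylbut-2-enoic acid (angelic acid)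
Product: 21 (1S,3R,3aS,4S,8S,8aR)-1-(acetyloxy)-8-(benzoyloxy)-3-hydroxy-6,8a-dimethyl-3-(propan-2-yl)-1,2,3,3a,4,5,8,8a-octahydroazulen-4-yl (2Z)-2-methylbut-2-enoate, via mixed anhydride 20 (not isolated)
Conditions: 19, 2,4,6-trichlorobenzoyl chloride, Et3N, toluene, rt; then 18, toluene, 80 °C (no DMAP)
Reagents that add atoms: none
Why: Yamaguchi-type esterification: the mixed anhydride of angelic acid acylates the secondary 4α-hydroxyl in hot toluene without DMAP, conditions under which the (Z)-2-methylbut-2-enoate does not isomerise to the tiglate, and the tertiary 3β-OH stays free.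

**Compound list**

1 | cyclohex-2-en-1-one | O=C1C=CCCC1 | starting material
2 | 2-iodocyclohex-2-en-1-one | O=C1C(I)=CCCC1 | intermediate
3 | butane-2,3-dione | CC(=O)C(C)=O | starting material
4 | 3-[2-(4-methylbenzenesulfonyl)hydrazinylidene]butan-2-one | CC(=O)C(C)=NNS(=O)(=O)c1ccc(C)cc1 | intermediate
5 | 3-diazobutan-2-one | CC(=O)C(C)=[N+]=[N-] | intermediate
6 | (2R)-2-acetyl-3-iodo-2-methylcyclohept-3-en-1-one | O=C1CCCC=C(I)[C@]1(C)C(C)=O | intermediate
7 | (2R)-2-acetyl-3-iodo-2-methylcyclohepta-3,6-dien-1-one | O=C1C=CCC=C(I)[C@]1(C)C(C)=O | intermediate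
8 | 1-[(1S)-2-iodo-1,5-dimethyl-7-(trimethylsilyloxy)cyclohepta-2,6-dien-1-yl]ethan-1-one (C5 epimers) | C[Si](C)(C)OC1=CC(C)CC=C(I)[C@]1(C)C(C)=O | intermediate
9 | (2R)-2-acetyl-3-iodo-2,6-dimethylcyclohepta-3,6-dien-1-one | O=C1C=C(C)CC=C(I)[C@]1(C)C(C)=O | intermediate
10 | 2-methylpropanal | CC(C)C=O | starting material
11 | (2R)-2-acetyl-3-(1-hydroxy-2-methylpropyl)-2,6-dimethylcyclohepta-3,6-dien-1-one (carbinol epimers) | O=C1C=C(C)CC=C(C(O)C(C)C)[C@]1(C)C(C)=O | intermediate
12 | (2R)-2-acetyl-2,6-dimethyl-3-(2-methylpropanoyl)cyclohepta-3,6-dien-1-one | O=C1C=C(C)CC=C(C(=O)C(C)C)[C@]1(C)C(C)=O | intermediate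
13 | (2R,3R,4S)-2-acetyl-2,6-dimethyl-3-(2-methylpropanoyl)-4-(4,4,5,5-tetramethyl-1,3,2-dioxaborolan-2-yl)cyclohept-6-en-1-one | CC1(C)OB(OC1(C)C)[C@H]2CC(C)=CC(=O)[C@@](C)(C(C)=O)[C@@H]2C(=O)C(C)C | intermediate
14 | 3β-hydroxy-6,8aβ-dimethyl-3α-(propan-2-yl)-4α-(pinacolboryl)-3aα-H-2,3,3a,4,5,8a-hexahydroazulene-1,8-dione | CC1(C)OB(OC1(C)C)[C@H]2CC(C)=CC(=O)[C@@]3(C)C(=O)C[C@@](O)(C(C)C)[C@H]23 | intermediate
15 | 1α,3β-dihydroxy-6,8aβ-dimethyl-3α-(propan-2-yl)-4α-(pinacolboryl)-3aα-H-1,2,3,3a,4,5-hexahydroazulen-8(8aH)-one | CC1(C)OB(OC1(C)C)[C@H]2CC(C)=CC(=O)[C@@]3(C)[C@@H](O)C[C@@](O)(C(C)C)[C@H]23 | intermediate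
16 | 1α-acetoxy-6,8aβ-dimethyl-3α-(propan-2-yl)-4α-(pinacolboryl)-3aα-H-1,2,3,3a,4,5,8,8a-octahydroazulene-3β,8β-diol | CC1(C)OB(OC1(C)C)[C@H]2CC(C)=C[C@H](O)[C@@]3(C)[C@@H](OC(C)=O)C[C@@](O)(C(C)C)[C@H]23 | intermediate
17 | 1α-acetoxy-8β-benzoyloxy-6,8aβ-dimethyl-3α-(propan-2-yl)-4α-(pinacolboryl)-3aα-H-1,2,3,3a,4,5,8,8a-octahydroazulen-3β-ol | CC1(C)OB(OC1(C)C)[C@H]2CC(C)=C[C@H](OC(=O)c4ccccc4)[C@@]3(C)[C@@H](OC(C)=O)C[C@@](O)(C(C)C)[C@H]23 | intermediate
18 | 1α-acetoxy-8β-benzoyloxy-6,8aβ-dimethyl-3α-(propan-2-yl)-3aα-H-1,2,3,3a,4,5,8,8a-octahydroazulene-3β,4α-diol | O[C@H]1CC(C)=C[C@H](OC(=O)c2ccccc2)[C@@]3(C)[C@@H](OC(C)=O)C[C@@](O)(C(C)C)[C@H]13 | intermediate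
19 | (2Z)-2-methylbut-2-enoic acid (angelic acid) | C/C=C(/C)C(=O)O | starting material
20 | (2Z)-2-methylbut-2-enoic 2,4,6-trichlorobenzoic anhydride | C/C=C(/C)C(=O)OC(=O)c1c(Cl)cc(Cl)cc1Cl | intermediate
21 | (1S,3R,3aS,4S,8S,8aR)-1-(acetyloxy)-8-(benzoyloxy)-3-hydroxy-6,8a-dimethyl-3-(propan-2-yl)-1,2,3,3a,4,5,8,8a-octahydroazulen-4-yl (2Z)-2-methylbut-2-enoate | C/C=C(/C)C(=O)O[C@H]1CC(C)=C[C@H](OC(=O)c2ccccc2)[C@@]2(C)[C@@H](OC(C)=O)C[C@@](O)(C(C)C)[C@H]12 | target

**Step count**

Total: 14 steps. Longest linear sequence: 13 steps (1 and 3–14, from cyclohex-2-en-1-one); step 2 makes the diazo partner.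

**Steps most likely to fail, and fallbacks**

Step 3, the new ring expansion. The risks are addition at the enone β-carbon or dipolar cycloaddition, migration of CH2 instead of the iodoalkenyl carbon, epoxide formation, and low ee. The fallback uses known chemistry, sets out from 2 and returns at 6. The lithium salt of 1-diazopropan-2-one (LDA, THF, −78 °C) is added to the ketone of 2 to give the diazo aldol adduct 1-diazo-1-(1-hydroxy-2-iodocyclohex-2-en-1-yl)propan-2-one F1. Rh2(OAc)4 (1 mol %, CH2Cl2, rt) then triggers the carbenoid 1,2-alkenyl shift to the ring-expanded β-diketone 2-acetyl-3-iodocyclohept-3-en-1-one F2. Enantioselective phase-transfer C-methylation of this cyclic β-diketone (MeI, CsOH·H2O, 1 mol % C2-symmetric N-spiro binaphthyl quaternary ammonium bromide, toluene, −40 °C) installs the quaternary centre and gives 6.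

Step 11, the Evans–Tishchenko reduction on an enone. The risks are slow hydride transfer to the conjugated ketone, reduction of the enone by SmI2, and 1,3-acyl migration. The fallback sets out from 15 and returns at 16 by separating the two events. The secondary 1α-hydroxyl is acetylated (Ac2O, pyridine, CH2Cl2, 0 °C) to 1α-acetoxy-3β-hydroxy-6,8aβ-dimethyl-3α-(propan-2-yl)-4α-(pinacolboryl)-1,2,3,3a,4,5-hexahydroazulen-8(8aH)-one F3. Luche reduction (NaBH4, CeCl3·7H2O, MeOH, −78 °C), with hydride approaching anti to the 8a-methyl group, then gives 16.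

Step 14, angeloylation of a hindered secondary alcohol. The risks are low conversion and Z→E isomerisation to the tiglate. The fallback sets out from 18 and returns at 21 by building the Z-alkene on the substrate. Alcohol 18 is coupled with 2-[bis(2,2,2-trifluoroethoxy)phosphoryl]propanoic acid (EDC·HCl, DMAP, CH2Cl2, rt) to give the 4α-O-{2-[bis(2,2,2-trifluoroethoxy)phosphoryl]propanoyl} ester of 18 F4. Still–Gennari olefination with acetaldehyde (KHMDS, 18-crown-6, THF, −78 °C) then forms the (Z)-2-methylbut-2-enoate and gives 21.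

**Further compounds**

F1 | step 3 | 1-diazo-1-(1-hydroxy-2-iodocyclohex-2-en-1-yl)propan-2-one (racemic) | CC(=O)C(=[N+]=[N-])C1(O)CCCC=C1I
F2 | step 3 | 2-acetyl-3-iodocyclohept-3-en-1-one (racemic, enolisable) | CC(=O)C1C(=O)CCCC=C1I
F3 | step 11 | 1α-acetoxy-3β-hydroxy-6,8aβ-dimethyl-3α-(propan-2-yl)-4α-(pinacolboryl)-3aα-H-1,2,3,3a,4,5-hexahydroazulen-8(8aH)-one | CC1(C)OB(OC1(C)C)[C@H]2CC(C)=CC(=O)[C@@]3(C)[C@@H](OC(C)=O)C[C@@](O)(C(C)C)[C@H]23
F4 | step 14 | 1α-acetoxy-8β-benzoyloxy-3β-hydroxy-6,8aβ-dimethyl-3α-(propan-2-yl)-1,2,3,3a,4,5,8,8a-octahydroazulen-4α-yl 2-[bis(2,2,2-trifluoroethoxy)phosphoryl]propanoate | CC(C(=O)O[C@H]1CC(C)=C[C@H](OC(=O)c2ccccc2)[C@@]3(C)[C@@H](OC(C)=O)C[C@@](O)(C(C)C)[C@H]13)P(=O)(OCC(F)(F)F)OCC(F)(F)F
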